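**Plan**
1. Retrosynthetic cuts, in order. (a) The bond from ring A C5 to purine C8. (b) The ring A C3–O bond of the diaryl ether, which opens the 14-membered ring (ring A C1–C2–C3, O, ring B C1'–C4', CH2, CH, CH2, NH, CH, CH2). (c) The two piperazine CH2–N units, taken back to the two amide bonds of a tyrosine–tyrosine diketopiperazine.
2. Enabling feature. Ring A is a tyrosine phenol (C4–OH) whose two ortho carbons carry the ring B oxygen (C3) and purine C8 (C5). Ring B is a second tyrosine phenol bound through its own oxygen, and both benzyl arms stand cis on the piperazine. Ring A therefore maps onto 3,5-diiodotyrosine: one iodine leaves in an oxidative phenol C–O coupling, and the other stays as the handle for the purine.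
3. Helpers. Two chlorines on ring B raise its oxidation potential and block C–C coupling. The N-Boc groups shield the amines and push both arms pseudoaxial. The others are a para-methoxy dienone oxidation level of ring A, a benzyl ether, and the deoxyribose of the purine partner. All leave in steps 6, 10 and 11.
4. Forward order: dipeptide, diketopiperazine ring, piperazine by reduction, then the 14-membered ring as the last ring closed. The purine bicycle is bought intact as 8-bromo-2'-deoxyguanosine and attached afterwards by Suzuki–Miyaura coupling, because guanine would not survive the oxidant.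
5. Stereochemistry: both (S) centres come from L-tyrosine. After reduction of the diketopiperazine they are no longer enolizable, and no later step touches them.

Key step: step 5

Remark: 1, 3 and 14 are taken as catalogue compounds. Free 8-arylguanines interconvert between the N9-H and N7-H forms, so cleavage of the N9 glycoside gives the compound drawn as the N7-H tautomer. Ring A is numbered from its CH2-bearing carbon (C1), ring B from its oxygen-bearing carbon (C1').

Step 1
Reactants: 1 L-tyrosine methyl ester hydrochloride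
Product: 2 3,5-dichloro-L-tyrosine methyl ester hydrochloride
Conditions: SO2Cl2 (2.2 equiv), AcOH, rt
Reagents that add atoms: sulfuryl chloride, O=S(=O)(Cl)Cl
Why: Electrophilic aromatic chlorination: the phenol directs both chlorines to its two free ortho carbons (para is blocked), the ammonium form keeps nitrogen out of the reaction, and the stereocentre is not involved.

Step 2
Reactants: 2 3,5-dichloro-L-tyrosine methyl ester hydrochloride; 3 N-Boc-3,5-diiodo-L-tyrosine
Product: 4 dipeptide Boc-L-Tyr(3,5-I2)-L-Tyr(3,5-Cl2)-OMe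
Conditions: EDC·HCl, HOBt, N-methylmorpholine, DMF, 0 °C → rt
Reagents that add atoms: none
Why: Carbodiimide/HOBt amide coupling: the urethane-protected acid cannot racemize through an oxazolone, and the hindered, weakly nucleophilic dihalophenols do not compete with the primary amine.

Step 3
Reactants: 4 dipeptide Boc-L-Tyr(3,5-I2)-L-Tyr(3,5-Cl2)-OMe
Product: 6 (3S,6S)-3-(3,5-dichloro-4-hydroxybenzyl)-6-(4-hydroxy-3,5-diiodobenzyl)piperazine-2,5-dione, via free-amine dipeptide 5 (not isolated)
Conditions: HCO2H, rt; evaporate; 2-butanol–toluene 4:1, reflux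
Reagents that add atoms: none
Why: Acidolysis of the Boc group followed by thermal 6-exo-trig aminolysis of the methyl ester (diketopiperazine formation from a dipeptide ester) under neutral to weakly acidic conditions that should leave both alpha carbons (S) configured.

Step 4
Reactants: 6 (3S,6S)-3-(3,5-dichloro-4-hydroxybenzyl)-6-(4-hydroxy-3,5-diiodobenzyl)piperazine-2,5-dione
Product: 8 di-tert-butyl (2S,5S)-2-(3,5-dichloro-4-hydroxybenzyl)-5-(4-hydroxy-3,5-diiodobenzyl)piperazine-1,4-dicarboxylate, via free piperazine 7 (not isolated)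
Conditions: BH3·THF (excess), THF, reflux; MeOH, then 1 M HCl–MeOH, 50 °C; concentrate; Boc2O (2.1 equiv), NaHCO3, THF–H2O, rt
Reagents that add atoms: di-tert-butyl dicarbonate, CC(C)(C)OC(=O)OC(=O)OC(C)(C)C
Why: Borane reduction of both lactams to amines, which leaves aryl iodides and chlorides alone and removes the only enolizable positions without epimerization, followed by chemoselective N-acylation with Boc2O (amines react far faster than the hindered dihalophenols).

Step 5
Reactants: 8 di-tert-butyl (2S,5S)-2-(3,5-dichloro-4-hydroxybenzyl)-5-(4-hydroxy-3,5-diiodobenzyl)piperazine-1,4-dicarboxylate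
Product: 10 macrocyclic methoxy dienone (14-membered ring closed; ring A = 2-aryloxy-6-iodo-4-methoxycyclohexa-2,5-dienone), via ipso adduct 9 (not isolated)
Conditions: Tl(NO3)3·3H2O (3 equiv), MeOH–THF 5:1, high dilution (1 mM), −10 → 0 °C; aq NaHCO3 work-up
Reagents that add atoms: methanol, CO
Why: Trivalent thallium takes two electrons from the phenol of lower oxidation potential, the 2,6-diiodophenol ring A, the ring B hydroxyl oxygen adds to the iodine-bearing ortho carbon C3 of the resulting phenoxenium ion to give ipso adduct 9, and 9 loses iodide and takes up methanol at the para carbon C1 to give the cross-conjugated dienone 10. The closest known reaction type is the Tl(NO3)3 oxidative C–O coupling of two ortho,ortho'-dihalogenated tyrosine phenols to isodityrosine-type macrocyclic diaryl ethers, which has been shown on peptides and on N-acylated bis(hydroxybenzyl)piperazines. Only the 14-membered ring closes, by attack of oxygen on a trigonal carbon whose C2=C3 bond lies inside the new ring (14-endo-trig), and because C3 becomes tetrahedral in 9 and C1 in 10 the ring closes on a puckered, non-aromatic ring A, so that the strain of the meta,para-cyclophane is paid only in the aromatization of step 6. The tetrahedral carbons C3 of 9 and C1 of 10 should arise by approach from the open outer face of ring A, need no control because both are erased in step 6 (they are therefore left undefined in the SMILES), and the two piperazine stereocentres lie two bonds away from any redox event and are not touched. The step needs direction (ring A oxidized, ring B nucleophile), C–O instead of C–C coupling and ring closure instead of chain growth: the gap in oxidation potential between the diiodo- and the dichlorophenol secures the first, the four halogens on all ortho carbons the second, and high dilution together with the cis arms, held pseudoaxial on one face of a twist-boat piperazine by allylic strain against the two N-Boc groups, the third. Once closed, ring B has no free hydroxyl group and ring A is a dienone, so oxidation stops by itself, and the surviving iodine stands on C5, the carbon that must later carry C8 of the purine.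

Step 6
Reactants: 10 macrocyclic methoxy dienone
Product: 11 macrocyclic iodophenol (ring A: C3–O–ring B / C4–OH / C5–I; ring B 2',6'-dichloro; N,N'-di-Boc)
Conditions: Zn dust, AcOH–THF 1:1, rt
Reagents that add atoms: none
Why: Zinc–acetic acid reductive aromatization of a para-quinol ether: electron transfer to the dienone expels the C1 methoxide and the gain of aromaticity pays for the strain of the cyclophane, while aryl C–I and C–Cl bonds and the carbamates are inert to Zn/AcOH at room temperature.

Step 7
Reactants: 11 macrocyclic iodophenol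
Product: 12 macrocyclic iodide benzyl ether (C4–OBn)
Conditions: BnBr, K2CO3, DMF, 40 °C
Reagents that add atoms: benzyl bromide, BrCc1ccccc1
Why: Williamson ether synthesis on the only free phenol, needed because a free ortho hydroxyl group would favour hydrodeiodination during the borylation; the benzyl group leaves later together with the chlorines.

Step 8
Reactants: 12 macrocyclic iodide benzyl ether
Product: 13 macrocyclic pinacol boronate (C5–Bpin)
Conditions: B2pin2, PdCl2(dppf) (5 mol %), KOAc, dioxane, 85 °C
Reagents that add atoms: bis(pinacolato)diboron, CC1(C)OB(OC1(C)C)B1OC(C)(C)C(C)(C)O1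
Why: Miyaura borylation: zerovalent palladium inserts into the C5–I bond far faster than into the two flanked C–Cl bonds of ring B, and KOAc is too weak a base to start a Suzuki-type homocoupling.

Step 9
Reactants: 13 macrocyclic pinacol boronate; 14 8-bromo-2'-deoxyguanosine
Product: 15 C8-arylated 2'-deoxyguanosine (ring A C5 bound to purine C8; OBn, two Cl and two Boc still in place)
Conditions: Pd(OAc)2 (10 mol %), P(C6H4-3-SO3Na)3, Na2CO3, DMF–H2O 2:1, 80 °C
Reagents that add atoms: none
Why: Suzuki–Miyaura coupling of an unprotected 8-bromopurine nucleoside with an arylboron reagent in aqueous medium with a sulfonated phosphine, a known way to C8-aryl-2'-deoxyguanosines including ortho-oxygenated aryl groups, in which the sugar blocks N9 and lends solubility and the aryl chlorides stay inert.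

Step 10
Reactants: 15 C8-arylated 2'-deoxyguanosine
Product: 16 chlorine-free, debenzylated N,N'-di-Boc nucleoside
Conditions: H2 (4 bar), 10% Pd/C, NaOAc, MeOH–THF, rt
Reagents that add atoms: none
Why: Catalytic hydrogenolysis over Pd/C removes both helper chlorines (hydrodechlorination, buffered by acetate) and the benzyl ether in one operation, while the purine, carbamates, glycoside and diaryl ether are inert.

Step 11
Reactants: 16 chlorine-free, debenzylated N,N'-di-Boc nucleoside
Product: 17 guanipiperazine A
Conditions: TFA–H2O 4:1, 40 °C; evaporate; weakly basic ion-exchange resin, H2O–MeOH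
Reagents that add atoms: none
Why: Acidolysis cleaves both Boc groups and hydrolyses the N-glycosidic bond (acid depurination, especially fast for C8-aryl-2'-deoxyguanosines), the liberated amines stay protonated and so do not condense with the released sugar, and no stereocentre of the piperazine is affected.

**Compound list**
1 | L-tyrosine methyl ester hydrochloride | COC(=O)[C@@H](N)Cc1ccc(O)cc1.Cl | starting material
2 | 3,5-dichloro-L-tyrosine methyl ester hydrochloride | COC(=O)[C@@H](N)Cc1cc(Cl)c(O)c(Cl)c1.Cl | intermediate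
3 | N-Boc-3,5-diiodo-L-tyrosine | CC(C)(C)OC(=O)N[C@@H](Cc1cc(I)c(O)c(I)c1)C(=O)O | starting material
4 | Boc-L-Tyr(3,5-I2)-L-Tyr(3,5-Cl2)-OMe | CC(C)(C)OC(=O)N[C@@H](Cc1cc(I)c(O)c(I)c1)C(=O)N[C@@H](Cc1cc(Cl)c(O)c(Cl)c1)C(=O)OC | intermediate
5 | H-L-Tyr(3,5-I2)-L-Tyr(3,5-Cl2)-OMe (free-amine dipeptide, not isolated) | N[C@@H](Cc1cc(I)c(O)c(I)c1)C(=O)N[C@@H](Cc1cc(Cl)c(O)c(Cl)c1)C(=O)OC | intermediate
6 | (3S,6S)-3-(3,5-dichloro-4-hydroxybenzyl)-6-(4-hydroxy-3,5-diiodobenzyl)piperazine-2,5-dione | O=C1N[C@@H](Cc2cc(Cl)c(O)c(Cl)c2)C(=O)N[C@H]1Cc1cc(I)c(O)c(I)c1 | intermediate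
7 | (2S,5S)-2-(3,5-dichloro-4-hydroxybenzyl)-5-(4-hydroxy-3,5-diiodobenzyl)piperazine (not isolated) | C1N[C@@H](Cc2cc(Cl)c(O)c(Cl)c2)CN[C@H]1Cc1cc(I)c(O)c(I)c1 | intermediate
8 | di-tert-butyl (2S,5S)-2-(3,5-dichloro-4-hydroxybenzyl)-5-(4-hydroxy-3,5-diiodobenzyl)piperazine-1,4-dicarboxylate | C1N(C(=O)OC(C)(C)C)[C@@H](Cc2cc(Cl)c(O)c(Cl)c2)CN(C(=O)OC(C)(C)C)[C@H]1Cc1cc(I)c(O)c(I)c1 | intermediate
9 | ipso adduct: 14-membered ring closed through O–C3; ring A = 6-aryloxy-2,6-diiodocyclohexa-2,4-dienone (C3 sp3 with I and O–ring B, configuration undefined; C4=O; C5–I); ring B 2',6'-dichloro; N,N'-di-Boc (S,S)-piperazine (not isolated) | IC1=CC2=CC(I)(C1=O)Oc3c(Cl)cc(cc3Cl)C[C@H]4CN(C(=O)OC(C)(C)C)[C@H](CN4C(=O)OC(C)(C)C)C2 | intermediate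
10 | methoxy dienone macrocycle: ring A = 2-aryloxy-6-iodo-4-methoxycyclohexa-2,5-dienone (C1 sp3 with OMe and CH2, configuration undefined; C3–O–ring B; C4=O; C5–I); ring B 2',6'-dichloro; N,N'-di-Boc (S,S)-piperazine | IC1=CC2(OC)C=C(C1=O)Oc3c(Cl)cc(cc3Cl)C[C@H]4CN(C(=O)OC(C)(C)C)[C@H](CN4C(=O)OC(C)(C)C)C2 | intermediate
11 | macrocyclic iodophenol: aromatic ring A with C3–O–ring B, C4–OH, C5–I; ring B 2',6'-dichloro; N,N'-di-Boc (S,S)-piperazine | Ic1cc2cc(c1O)Oc3c(Cl)cc(cc3Cl)C[C@H]4CN(C(=O)OC(C)(C)C)[C@H](CN4C(=O)OC(C)(C)C)C2 | intermediate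
12 | C4-O-benzyl ether of 11 | Ic1cc2cc(c1OCc5ccccc5)Oc3c(Cl)cc(cc3Cl)C[C@H]4CN(C(=O)OC(C)(C)C)[C@H](CN4C(=O)OC(C)(C)C)C2 | intermediate
13 | C5 pinacol boronate (I of 12 replaced by Bpin) | CC1(C)OB(OC1(C)C)c1cc2cc(c1OCc5ccccc5)Oc3c(Cl)cc(cc3Cl)C[C@H]4CN(C(=O)OC(C)(C)C)[C@H](CN4C(=O)OC(C)(C)C)C2 | intermediate
14 | 8-bromo-2'-deoxyguanosine | Nc1nc2c(nc(Br)n2[C@H]3C[C@H](O)[C@@H](CO)O3)c(=O)[nH]1 | starting material
15 | 8-aryl-2'-deoxyguanosine: purine C8 bound to ring A C5 of the O-benzyl, 2',6'-dichloro, N,N'-di-Boc macrocycle | Nc1nc2c(nc(-c3cc4cc(c3OCc5ccccc5)Oc6c(Cl)cc(cc6Cl)C[C@H]7CN(C(=O)OC(C)(C)C)[C@H](CN7C(=O)OC(C)(C)C)C4)n2[C@H]8C[C@H](O)[C@@H](CO)O8)c(=O)[nH]1 | intermediate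
16 | 8-aryl-2'-deoxyguanosine with free C4–OH, chlorine-free ring B, N,N'-di-Boc | Nc1nc2c(nc(-c3cc4cc(c3O)Oc6ccc(cc6)C[C@H]7CN(C(=O)OC(C)(C)C)[C@H](CN7C(=O)OC(C)(C)C)C4)n2[C@H]8C[C@H](O)[C@@H](CO)O8)c(=O)[nH]1 | intermediate
17 | guanipiperazine A | Nc1nc2nc(-c3cc4cc(c3O)Oc3ccc(cc3)C[C@H]3CN[C@H](CN3)C4)[nH]c2c(=O)[nH]1 | target

**Step count**
Total steps: 11. Longest linear sequence: 11 steps (1 → 17); 3 and 14 enter as bought compounds.

**Steps most likely to fail**

Step 5. Methanol may capture the oxidized ring A before the ring B oxygen arrives. Chains may couple with one another in spite of the dilution, or the wrong ring may be oxidized.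
The fallback is a redox-neutral, copper-catalysed Ullmann ether macrocyclization in which ring B needs no blocking groups. It sets out from 1 and 3 and comes back at 16. 1 and 3 are joined (EDC·HCl, HOBt, N-methylmorpholine, DMF) to the dipeptide Boc-L-Tyr(3,5-I2)-L-Tyr-OMe F1. Formic acid should free the amine H-L-Tyr(3,5-I2)-L-Tyr-OMe F2, which on heating in 2-butanol–toluene should close to the diketopiperazine F3. BH3·THF should give the piperazine F4, and Boc2O its bis-carbamate F5. BnBr with KHCO3 in DMF should benzylate only the far more acidic diiodophenol, giving the mono-benzyl ether F6. CuI, N,N-dimethylglycine and Cs2CO3 in dioxane at 90 °C under high dilution should then join the ring B phenoxide to one of the two equivalent C–I carbons. This reaction type has precedent for 14-membered meta,para-cyclophane diaryl ethers and should give the macrocyclic iodide F7. Miyaura borylation should give the boronate F8, and Suzuki–Miyaura coupling with 14 as in step 9 the nucleoside F9. Hydrogenolysis of the benzyl ether (H2, Pd/C, MeOH) should give 16.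

Step 9. The electron-rich ortho-alkoxy boronate may protodeboronate in hot aqueous base. Oxidative addition to the deprotonated bromoguanine may be slow, and the two partners may dissolve poorly in a common medium.
The fallback is a neutral, anhydrous Stille coupling with a lipophilic purine partner. It sets out from 12 and 14 and comes back at 15. With (Me3Sn)2 and Pd(PPh3)4 in toluene at 100 °C, 12 should give the aryltrimethylstannane F10. With TBSCl and imidazole in DMF, 14 should give the 3',5'-bis-O-TBS ether F11. The two should couple (Pd(PPh3)4, CuI, DMF, 90 °C) to the silylated C8-aryl nucleoside F12, and Bu4NF in THF should return 15.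

Step 10. Binding of the purine to the palladium surface may stall the hydrodechlorination after the first chlorine or before debenzylation.
The fallback changes the order of events so that the metal never meets the purine. It sets out from 13 and comes back at 16. 13 is hydrogenated first (H2, Pd/C, NaOAc, MeOH–THF; the C–B bond is inert) to the chlorine-free ortho-hydroxyaryl boronate F13. This is then coupled with 14 under the conditions of step 9, a coupling type known for ortho-hydroxyphenyl boron reagents, to give 16 directly.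

**Further compounds**
F1 | step 5 | Boc-L-Tyr(3,5-I2)-L-Tyr-OMe | CC(C)(C)OC(=O)N[C@@H](Cc1cc(I)c(O)c(I)c1)C(=O)N[C@@H](Cc1ccc(O)cc1)C(=O)OC
F2 | step 5 | H-L-Tyr(3,5-I2)-L-Tyr-OMe | N[C@@H](Cc1cc(I)c(O)c(I)c1)C(=O)N[C@@H](Cc1ccc(O)cc1)C(=O)OC
F3 | step 5 | (3S,6S)-3-(4-hydroxybenzyl)-6-(4-hydroxy-3,5-diiodobenzyl)piperazine-2,5-dione | O=C1N[C@@H](Cc2ccc(O)cc2)C(=O)N[C@H]1Cc1cc(I)c(O)c(I)c1
F4 | step 5 | (2S,5S)-2-(4-hydroxybenzyl)-5-(4-hydroxy-3,5-diiodobenzyl)piperazine | C1N[C@@H](Cc2ccc(O)cc2)CN[C@H]1Cc1cc(I)c(O)c(I)c1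
F5 | step 5 | N,N'-di-Boc derivative of F4 | C1N(C(=O)OC(C)(C)C)[C@@H](Cc2ccc(O)cc2)CN(C(=O)OC(C)(C)C)[C@H]1Cc1cc(I)c(O)c(I)c1
F6 | step 5 | F5 benzylated on the diiodophenol oxygen | C1N(C(=O)OC(C)(C)C)[C@@H](Cc2ccc(O)cc2)CN(C(=O)OC(C)(C)C)[C@H]1Cc1cc(I)c(OCc2ccccc2)c(I)c1
F7 | step 5 | chlorine-free analogue of 12 (macrocyclic iodide, C4–OBn) | Ic1cc2cc(c1OCc5ccccc5)Oc3ccc(cc3)C[C@H]4CN(C(=O)OC(C)(C)C)[C@H](CN4C(=O)OC(C)(C)C)C2
F8 | step 5 | chlorine-free analogue of 13 (C5–Bpin, C4–OBn) | CC1(C)OB(OC1(C)C)c1cc2cc(c1OCc5ccccc5)Oc3ccc(cc3)C[C@H]4CN(C(=O)OC(C)(C)C)[C@H](CN4C(=O)OC(C)(C)C)C2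
F9 | step 5 | chlorine-free analogue of 15 (C4–OBn nucleoside) | Nc1nc2c(nc(-c3cc4cc(c3OCc5ccccc5)Oc6ccc(cc6)C[C@H]7CN(C(=O)OC(C)(C)C)[C@H](CN7C(=O)OC(C)(C)C)C4)n2[C@H]8C[C@H](O)[C@@H](CO)O8)c(=O)[nH]1
F10 | step 9 | C5 trimethylstannane (I of 12 replaced by SnMe3) | C[Sn](C)(C)c1cc2cc(c1OCc5ccccc5)Oc3c(Cl)cc(cc3Cl)C[C@H]4CN(C(=O)OC(C)(C)C)[C@H](CN4C(=O)OC(C)(C)C)C2
F11 | step 9 | 8-bromo-3',5'-bis-O-(tert-butyldimethylsilyl)-2'-deoxyguanosine | Nc1nc2c(nc(Br)n2[C@H]3C[C@H](O[Si](C)(C)C(C)(C)C)[C@@H](CO[Si](C)(C)C(C)(C)C)O3)c(=O)[nH]1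
F12 | step 9 | 3',5'-bis-O-TBS ether of 15 | Nc1nc2c(nc(-c3cc4cc(c3OCc5ccccc5)Oc6c(Cl)cc(cc6Cl)C[C@H]7CN(C(=O)OC(C)(C)C)[C@H](CN7C(=O)OC(C)(C)C)C4)n2[C@H]8C[C@H](O[Si](C)(C)C(C)(C)C)[C@@H](CO[Si](C)(C)C(C)(C)C)O8)c(=O)[nH]1
F13 | step 10 | chlorine-free boronate with free C4–OH (C5–Bpin, N,N'-di-Boc) | CC1(C)OB(OC1(C)C)c1cc2cc(c1O)Oc3ccc(cc3)C[C@H]4CN(C(=O)OC(C)(C)C)[C@H](CN4C(=O)OC(C)(C)C)C2
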